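The earlier runs and the new flask stem from a simulated flask with constants of no real substance; the scatter is artificial.

What is left of the two substrates is what is asked, so I reckon the leftover first and the clock last.

| flask | left-handed substrate | right-handed substrate | coupling partner | precatalyst | remark | time |
|---|---|---|---|---|---|---|
| alpha | 0.10 M | 0.10 M | 0.10 M (fed, over 50 min) | 2.5 mM | run made earlier; the fed solution adds 1.0 times the starting volume |  |
| Friday's | 0.050 M | 0.050 M | 0.100 M (fed, over 50 min) | 2.5 mM | the fed solution adds 1.0 times the starting volume | 30 h |
| Wednesday's | 0.050 M | 0.050 M | 0.100 M (fed, over 50 min) | 2.5 mM | the fed solution adds 1.0 times the starting volume | 20 h |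

alpha run (percent of the left-handed substrate and right-handed substrate together charged)

| time / h | right-handed substrate / % | left-handed substrate / % |
|---|---|---|
| 1.50 | 50.0 | 49.5 |
| 3.00 | 50.0 | 48.6 |
| 5.00 | 49.9 | 46.5 |
| 6.00 | 49.6 | 46.0 |

(scatter of a reading: 0.3 percentage points)

- free catalyst is single-handed; left-handed substrate and right-handed substrate are mirror images of each other, charged as a racemate, each of them at the stated concentration
- charges are per starting volume, the dose included; the dosed solution carries all of it
- the numbers in the tables scatter by 0.3 percentage points (one standard deviation)
- an excess is below zero if the other one leads

1. which of the two ends with the higher excess of right-handed substrate over left-handed substrate among what is left of the two ("neither" if they lie within 2 percentage points) (Friday's / Wednesday's / neither)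
2. excess of right-handed substrate over left-handed substrate among what is left of the two at the end, Friday's
3. excess of right-handed substrate over left-handed substrate among what is left of the two at the end, Wednesday's

Which hand goes, and by what ratio? In the alpha run at 6.00 h, I take the selectivity factor s, the logarithm of the fraction of left-handed substrate left over the logarithm of the fraction of right-handed substrate left, and read 10.4. This is a rough reading, since the right-handed loss of 0.4 percentage points stands against a scatter of 0.3 points. If both hands react first order through the same catalyst and partner, s holds at every moment. With r the fraction of left-handed substrate left and q the s-th root of r, the excess is then (q−r)/(q+r), which has no clock in it.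

How far does r fall? Friday's and Wednesday's carry the alpha run's partner, precatalyst and feed, so I carry over its fractional loss of left-handed substrate. That loss is speeding up, from 0.0122 h⁻¹ early to 0.0183 h⁻¹ later. Running straight on at the later figure, my rough estimate gives r of 71.2% for Wednesday's and 59.3% for Friday's.

What excess follows? My rule gives 15.2% for Wednesday's and 23.2% for Friday's, a gap wider than the margin of 2 points.

The forecast also names Friday's but stands higher than my figures, at 26% for Friday's and 19% for Wednesday's, reasoning that “Longer time therefore gives higher excess unless the catalyst dies”.

The flasks give 28.1% for Friday's and 20.6% for Wednesday's, so Friday's leads.

    coupling partner + free catalyst → spent catalyst (k = 1.30 M⁻¹ h⁻¹)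
    precatalyst → free catalyst (k = 0.130 h⁻¹)
    left-handed product ⇌ right-handed product (k = 0.950 h⁻¹)
    coupling partner + free catalyst + left-handed substrate → free catalyst + left-handed product (k = 970 M⁻² h⁻¹)
    coupling partner + free catalyst + right-handed substrate → free catalyst + right-handed product (k = 73.0 M⁻² h⁻¹)

Friday's and Wednesday's are one recipe stopped at different times, and that difference is the main reason for the gap: Wednesday's excess is 20.6% as it stands and 28.1% without the difference in time, a move of 7.5 points. Friday's keeps 54% of its left-handed substrate, and my s turns that into 27.5%, close to 28.1%, although spent catalyst stands at 66.9% there. In the neighbour like Wednesday's but with 0.40 M of coupling partner, 45% of the left-handed substrate remains, for which s gives 34.6%. The computed excess there is 35.1%.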